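Retrosynthetic cuts: the butenolide is opened at C13–C16 and C16–O (carbonylative lactonisation of a Z-13-iodoalkene). C15 and C14 are then removed (formaldehyde, diazophosphonate) to leave a C13 carboxyl, and the C17 carbinol is traced back to a C17 carboxyl.
Enabling feature: C17 sits on C8 and C13 ends the C9–C11–C12 chain, so C8, C9, C11, C12, C13 and C17 outline a six-membered ring C in which C13 and C17 are neighbours. They can be the ipso and ortho carbons of a sacrificial 3,5-dimethoxybenzene ring, which RuO4 later burns down to just these two carboxyl carbons.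
Key cut: C4–C5, C9–C10 and C8–C17 of the benzo-fused tricycle (rings A, B, C) are broken together. This leads to an acyclic (3R)-C3–C4 epoxide with E-C5=C10, E-C8=C9 and the aryl terminator.
Forward order: the chain grows from the arene (Heck reaction, then two Grignard/Johnson–Claisen/reduction cycles). C4 with its two oxymethyl arms is added by iodo-Wittig and Stille reactions, rings A, B and C close in one step, C3 is deoxygenated, the arene is degraded, and the butenolide ring is closed last.
Stereochemistry: C3 comes from a Sharpless epoxidation with D-(−)-tartrate. C5, C10, C9 and C8 are relayed from C3 and from the two E alkenes in the all-chair cyclisation. C4 is not stereogenic once both arms carry the same group.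

Key step: step 14

Remark: labdane numbering (C1–C20) is used for every intermediate; the target SMILES corresponds to the ent-labdane series with 5S,8S,9R,10S (1R,2S,4aS,8aS as a decalin); TBS stands for tert-butyldimethylsilyl; paraformaldehyde is written as its monomer.

Step 1
Reactants: 1 1-iodo-3,5-dimethoxybenzene; 2 allyl alcohol
Product: 3 3-(3,5-dimethoxyphenyl)propanal
Conditions: Pd(OAc)2 (2 mol%), n-Bu4NCl, NaHCO3, DMF, 40 °C
Reagents that add atoms: allyl alcohol (2), C=CCO
Why: Heck arylation of an allylic alcohol under chloride-assisted ligand-free conditions: carbopalladation at the terminal alkene carbon, β-hydride elimination toward the carbinol carbon and tautomerisation of the enol should give the saturated aldehyde (C13 and C17 in the ring, C12, C11 and C9 in the chain) in one operation, with no stereocentre formed.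

Step 2
Reactants: 3 3-(3,5-dimethoxyphenyl)propanal; 4 vinylmagnesium bromide
Product: 5 rac-5-(3,5-dimethoxyphenyl)pent-1-en-3-ol
Conditions: THF, −78 → 0 °C
Reagents that add atoms: vinylmagnesium bromide (4), C=C[Mg]Br
Why: Grignard 1,2-addition to an unhindered aldehyde brings in C8 and C7; the carbinol centre at C9 is racemic by design because step 3 erases it.

Step 3
Reactants: 5 rac-5-(3,5-dimethoxyphenyl)pent-1-en-3-ol; 6 triethyl orthoacetate
Product: 8 ethyl (4E)-7-(3,5-dimethoxyphenyl)hept-4-enoate, via ketene acetal 7 (not isolated)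
Conditions: 6 (excess), EtCO2H (cat.), 140 °C, ethanol distilled off
Reagents that add atoms: triethyl orthoacetate (6), CC(OCC)(OCC)OCC
Why: Johnson–Claisen rearrangement: acid-catalysed exchange and loss of ethanol give ketene acetal 7, whose chair transition state holds the arylethyl group equatorial because the alternative chair suffers a 1,3-diaxial clash with the ethoxy group, so C6 and C5 are added and the C8=C9 alkene should form with high E selectivity, which is why the orthoester variant is preferred to a plain vinyl ether Claisen reaction.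

Step 4
Reactants: 8 ethyl (4E)-7-(3,5-dimethoxyphenyl)hept-4-enoate
Product: 9 (4E)-7-(3,5-dimethoxyphenyl)hept-4-enal
Conditions: i-Bu2AlH (1.05 equiv), CH2Cl2, −78 °C
Reagents that add atoms: none
Why: Partial reduction of an ester with i-Bu2AlH: at −78 °C the aluminium hemiacetal survives until work-up, so the reaction should stop at the C5 aldehyde and leave the alkene and the arene untouched.

Step 5
Reactants: 9 (4E)-7-(3,5-dimethoxyphenyl)hept-4-enal; 10 isopropenylmagnesium bromide
Product: 11 rac-(6E)-9-(3,5-dimethoxyphenyl)-2-methylnona-1,6-dien-3-ol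
Conditions: THF, −78 → 0 °C
Reagents that add atoms: isopropenylmagnesium bromide (10), C=C(C)[Mg]Br
Why: Grignard 1,2-addition brings in C10, C20 and C1; the carbinol centre at C5 is again racemic and is erased in step 6.

Step 6
Reactants: 11 rac-(6E)-9-(3,5-dimethoxyphenyl)-2-methylnona-1,6-dien-3-ol; 6 triethyl orthoacetate
Product: 13 ethyl (4E,8E)-11-(3,5-dimethoxyphenyl)-4-methylundeca-4,8-dienoate, via ketene acetal 12 (not isolated)
Conditions: 6 (excess), EtCO2H (cat.), 140 °C, ethanol distilled off
Reagents that add atoms: triethyl orthoacetate (6), CC(OCC)(OCC)OCC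
Why: Second Johnson–Claisen rearrangement: in the chair of ketene acetal 12 the long chain is equatorial, away from the ethoxy group, and this substitution pattern (a 2-methylallyl alcohol) is the classical source of E-trisubstituted alkenes, here E-C5=C10 together with C2 and C3.

Step 7
Reactants: 13 ethyl (4E,8E)-11-(3,5-dimethoxyphenyl)-4-methylundeca-4,8-dienoate
Product: 14 (4E,8E)-11-(3,5-dimethoxyphenyl)-4-methylundeca-4,8-dienal
Conditions: i-Bu2AlH (1.05 equiv), CH2Cl2, −78 °C
Reagents that add atoms: none
Why: Partial ester reduction with i-Bu2AlH as in step 4, which should stop at the C3 aldehyde because the tetrahedral aluminate is stable at −78 °C.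

Step 8
Reactants: 14 (4E,8E)-11-(3,5-dimethoxyphenyl)-4-methylundeca-4,8-dienal; 15 ethyl (triphenylphosphoranylidene)acetate
Product: 17 ethyl (2Z,6E,10E)-13-(3,5-dimethoxyphenyl)-2-iodo-6-methyltrideca-2,6,10-trienoate, via iodo ylide 16 (not isolated)
Conditions: 15, N-iodosuccinimide, CH2Cl2, −20 °C; then 14, −20 °C → rt
Reagents that add atoms: ethyl (triphenylphosphoranylidene)acetate (15), CCOC(=O)C=P(c1ccccc1)(c1ccccc1)c1ccccc1; N-iodosuccinimide, O=C1CCC(=O)N1I
Why: Wittig olefination with a halogenated stabilised ylide: N-iodosuccinimide iodinates 15 and the succinimide anion deprotonates the salt to 16, which should add to the aldehyde with the usual preference of stabilised ylides for the ester trans to the chain (2Z), bringing in C4 and the first arm; the minor geometric isomer has to be removed by chromatography because it would be epoxidised with the opposite sense in step 12.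

Step 9
Reactants: 17 ethyl (2Z,6E,10E)-13-(3,5-dimethoxyphenyl)-2-iodo-6-methyltrideca-2,6,10-trienoate; 18 (tributylstannyl)methanol
Product: 19 ethyl (2E,6E,10E)-13-(3,5-dimethoxyphenyl)-2-(hydroxymethyl)-6-methyltrideca-2,6,10-trienoate
Conditions: Pd2(dba)3 (2.5 mol%), AsPh3 (10 mol%), CuI (10 mol%), NMP, 45 °C
Reagents that add atoms: (tributylstannyl)methanol (18), CCCC[Sn](CCCC)(CCCC)CO
Why: Stille coupling of an electron-poor alkenyl iodide with (tributylstannyl)methanol installs the second arm with retention of alkene geometry, and the weakly bound arsine ligand with CuI should make transmetallation fast enough at mild temperature to outrun an intramolecular Heck reaction with the C5=C10 alkene.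

Step 10
Reactants: 19 ethyl (2E,6E,10E)-13-(3,5-dimethoxyphenyl)-2-(hydroxymethyl)-6-methyltrideca-2,6,10-trienoate
Product: 20 ethyl (2E,6E,10E)-2-(TBSOCH2)-13-(3,5-dimethoxyphenyl)-6-methyltrideca-2,6,10-trienoate
Conditions: TBSCl, imidazole, DMF, rt
Reagents that add atoms: tert-butyldimethylsilyl chloride, CC(C)(C)[Si](C)(C)Cl
Why: Imidazole-promoted silylation of a primary alcohol, which marks the arm cis to the chain before the ester arm is unveiled.

Step 11
Reactants: 20 ethyl (2E,6E,10E)-2-(TBSOCH2)-13-(3,5-dimethoxyphenyl)-6-methyltrideca-2,6,10-trienoate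
Product: 21 (2Z,6E,10E)-2-(TBSOCH2)-13-(3,5-dimethoxyphenyl)-6-methyltrideca-2,6,10-trien-1-ol
Conditions: i-Bu2AlH (2.3 equiv), CH2Cl2, −78 → −20 °C
Reagents that add atoms: none
Why: 1,2-Reduction of an α,β-unsaturated ester with excess i-Bu2AlH should give the allylic alcohol without conjugate reduction or loss of the silyl ether, and leaves the free hydroxymethyl group trans to the chain.

Step 12
Reactants: 21 (2Z,6E,10E)-2-(TBSOCH2)-13-(3,5-dimethoxyphenyl)-6-methyltrideca-2,6,10-trien-1-ol
Product: 22 [(2S,3R)-2-(TBSOCH2)-3-[(3E,7E)-10-(3,5-dimethoxyphenyl)-3-methyldeca-3,7-dien-1-yl]oxiran-2-yl]methanol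
Conditions: Ti(OiPr)4 (10 mol%), D-(−)-diisopropyl tartrate (12 mol%), t-BuOOH, 4 Å molecular sieves, CH2Cl2, −20 °C
Reagents that add atoms: tert-butyl hydroperoxide, CC(C)(C)OO
Why: Sharpless asymmetric epoxidation: only the alkene that carries the titanium-bound allylic alkoxide is oxidised, so C5=C10, C8=C9 and the arene are spared, and with the D-(−)-tartrate ligand oxygen is delivered to the face of this 2,3-disubstituted allylic alcohol (free CH2OH trans to the chain, the fast and selective substrate class) that makes C3 R and, for the moment, C4 S.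

Step 13
Reactants: 22 [(2S,3R)-2-(TBSOCH2)-3-[(3E,7E)-10-(3,5-dimethoxyphenyl)-3-methyldeca-3,7-dien-1-yl]oxiran-2-yl]methanol
Product: 23 (3R)-2,2-bis(TBSOCH2)-3-[(3E,7E)-10-(3,5-dimethoxyphenyl)-3-methyldeca-3,7-dien-1-yl]oxirane
Conditions: TBSCl, imidazole, CH2Cl2, 0 °C → rt
Reagents that add atoms: tert-butyldimethylsilyl chloride, CC(C)(C)[Si](C)(C)Cl
Why: Imidazole-promoted silylation of the primary alcohol under conditions too mild for Payne rearrangement; with two identical arms C4 is no longer a stereocentre and 3R is the only stereochemical information carried into the key step.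

Step 14
Reactants: 23 (3R)-2,2-bis(TBSOCH2)-3-[(3E,7E)-10-(3,5-dimethoxyphenyl)-3-methyldeca-3,7-dien-1-yl]oxirane
Product: 24 (4bS,6aS,8R,10aS,10bR)-7,7-bis(TBSOCH2)-2,4-dimethoxy-10a-methyl-4b,5,6,6a,7,8,9,10,10a,10b,11,12-dodecahydrochrysen-8-ol (labdane locants 3R,5S,8S,9R,10S; rings A/B/C trans-anti-trans; 3-OH equatorial)
Conditions: MeAlCl2 (2.5 equiv), CH2Cl2, −78 °C
Reagents that add atoms: none
Why: MeAlCl2 binds the oxirane oxygen, the C4–O bond stretches and the C5=C10 π bond attacks C4 from the rear, the resulting C10 cation is captured by C9 of the E-C8=C9 alkene, and the charge developing at C8 is taken up at once by the arene carbon that lies ortho to one and para to the other methoxy group; the arenium proton is consumed by the Al–CH3 bond, so the medium stays free of Brønsted acid. The closest known reaction type is the Lewis acid-promoted, epoxide-initiated polyene cyclisation with an electron-rich aryl terminator, known for oxiranes that carry one oxymethyl group at the ionising carbon and, with other cationic initiators, for an internal E-1,2-disubstituted alkene followed by a methoxyaryl group. Ring A closes 6-endo at the alkene with opening of the oxirane at its fully substituted carbon (attack at C3 would need a strained 5-endo ring), ring B closes 6-endo at C8=C9, and ring C closes as a six-membered Friedel–Crafts alkylation. In the all-chair array the C3–O bond sits equatorial, so 3R fixes the face of C5=C10 that is attacked and thereby the absolute sense; anti addition across E-C5=C10 sets H-5 trans to the C10 methyl group, and anti addition across E-C8=C9 sets H-9 anti to that methyl group and H-8 trans to H-9, which places C11 and C17 equatorial. The step needs the cascade to outrun hydride shift in the opened oxirane and proton loss from C10: silyl ethers are the least electron-withdrawing and non-participating oxygen protection, −78 °C and a non-basic chlorinated solvent disfavour elimination, and the doubly activated arene assists closure at the otherwise secondary C8. Regiochemistry on the arene is not an issue because its two free ortho positions are equivalent.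

Step 15
Reactants: 24 tetracyclic alcohol (3R,5S,8S,9R,10S)
Product: 25 O-[(4bS,6aS,8R,10aS,10bR)-7,7-bis(TBSOCH2)-2,4-dimethoxy-10a-methyl-4b,5,6,6a,7,8,9,10,10a,10b,11,12-dodecahydrochrysen-8-yl] 1H-imidazole-1-carbothioate
Conditions: 1,1'-thiocarbonyldiimidazole, DMAP (cat.), toluene, 90 °C
Reagents that add atoms: 1,1'-thiocarbonyldiimidazole, S=C(n1ccnc1)n1ccnc1
Why: First half of the Barton–McCombie deoxygenation: acylation with thiocarbonyldiimidazole runs without an alkoxide, which avoids 1,5-silyl migration from the neighbouring arms, and is established for equatorial C3 alcohols next to a quaternary C4.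

Step 16
Reactants: 25 C3 imidazolylthiocarbonyl derivative
Product: 26 (4bS,6aS,10aS,10bR)-7,7-bis(TBSOCH2)-2,4-dimethoxy-10a-methyl-4b,5,6,6a,7,8,9,10,10a,10b,11,12-dodecahydrochrysene
Conditions: Bu3SnH, AIBN (cat.), toluene, 110 °C
Reagents that add atoms: none
Why: Barton–McCombie radical deoxygenation: the stannyl radical adds to sulfur, the secondary C3 radical is released and takes hydrogen from Bu3SnH, no leaving group sits on C2 or C4 so β-scission is not possible, and the four ring-fusion centres are not touched.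

Step 17
Reactants: 26 3-deoxy tetracycle
Product: 27 (1R,2S,4aS,8aS)-1-(2-carboxyethyl)-5,5-bis(TBSOCH2)-8a-methyldecahydronaphthalene-2-carboxylic acid
Conditions: RuCl3·3H2O (10 mol%), NaIO4 (excess), MeCN/EtOAc/H2O, rt
Reagents that add atoms: sodium periodate, [Na+].[O-]I(=O)(=O)=O; water, O
Why: RuO4-catalysed oxidative degradation of an arene (RuCl3 with NaIO4 as terminal oxidant in a nitrile-containing two-phase medium): the dimethoxybenzene ring is by far the most electron-rich site and should be cleaved down to the two ring carbons that bear alkyl groups, which stay behind as the C13 and C17 carboxyl groups, while the C8 centre and the hindered neopentyl silyl ethers are expected to survive.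

Step 18
Reactants: 27 C13,C17 diacid
Product: 28 methyl (1R,2S,4aS,8aS)-5,5-bis(TBSOCH2)-1-(3-methoxy-3-oxopropyl)-8a-methyldecahydronaphthalene-2-carboxylate
Conditions: MeI, K2CO3, DMF, rt
Reagents that add atoms: methyl iodide, C[I]
Why: O-Alkylation of the two carboxylates with methyl iodide (SN2) is insensitive to hindrance at C17 and harmless to silyl ethers, and the C17 ester is equatorial so that the mild base cannot change C8.

Step 19
Reactants: 28 C13,C17 dimethyl ester
Product: 29 methyl (1R,2S,4aS,8aS)-5,5-bis(TBSOCH2)-1-{3-[methoxy(methyl)amino]-3-oxopropyl}-8a-methyldecahydronaphthalene-2-carboxylate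
Conditions: MeNH(OMe)·HCl (1.2 equiv), i-PrMgCl (2.4 equiv), THF, −20 °C
Reagents that add atoms: N,O-dimethylhydroxylamine hydrochloride, CNOC.Cl
Why: Ester to Weinreb amide exchange with the chloromagnesium amide made in the flask: the unbranched C13 ester at the chain end should react well before the ring-bound secondary C17 ester that is flanked by C9, so a small excess of reagent at low temperature tells the two carboxyl carbons apart.

Step 20
Reactants: 29 C13 Weinreb amide C17 ester
Product: 30 3-[(1R,2S,4aS,8aS)-5,5-bis(TBSOCH2)-2-(hydroxymethyl)-8a-methyldecahydronaphthalen-1-yl]propanal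
Conditions: LiAlH4, THF, −78 → 0 °C
Reagents that add atoms: none
Why: Hydride reduction with built-in differentiation: LiAlH4 takes the C17 ester to the primary alcohol whereas the Weinreb amide stops at the chelated tetrahedral intermediate and releases the C13 aldehyde only on work-up.

Step 21
Reactants: 30 C17 alcohol C13 aldehyde; 31 dimethyl (1-diazo-2-oxopropyl)phosphonate
Product: 32 [(1R,2S,4aS,8aS)-1-(but-3-yn-1-yl)-5,5-bis(TBSOCH2)-8a-methyldecahydronaphthalen-2-yl]methanol
Conditions: 31, K2CO3, MeOH, rt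
Reagents that add atoms: dimethyl (1-diazo-2-oxopropyl)phosphonate (31), COP(=O)(OC)C(=[N+]=[N-])C(C)=O
Why: Ohira–Bestmann homologation (Seyferth–Gilbert type): methanolysis of 31 gives the diazomethylphosphonate anion, which adds to the aldehyde, loses phosphate and nitrogen and rearranges to the terminal alkyne, so C14 is added under conditions that tolerate the free alcohol and the silyl ethers, and no stereocentre lies next to the aldehyde.

Step 22
Reactants: 32 terminal alkyne; 33 paraformaldehyde
Product: 34 5-[(1R,2S,4aS,8aS)-5,5-bis(TBSOCH2)-2-(hydroxymethyl)-8a-methyldecahydronaphthalen-1-yl]pent-2-yn-1-ol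
Conditions: n-BuLi (2.2 equiv), THF, −78 °C; then (CH2O)n, −78 °C → rt
Reagents that add atoms: formaldehyde from paraformaldehyde (33), C=O
Why: Hydroxymethylation of a lithium acetylide: two equivalents of base deprotonate O17–H and C14–H, the carbon nucleophile adds irreversibly to formaldehyde and brings in C15, whereas the alkoxide adds only reversibly.

Step 23
Reactants: 34 propargylic alcohol
Product: 35 (2Z)-5-[(1R,2S,4aS,8aS)-5,5-bis(TBSOCH2)-2-(hydroxymethyl)-8a-methyldecahydronaphthalen-1-yl]-3-iodopent-2-en-1-ol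
Conditions: NaAlH2(OCH2CH2OMe)2 (excess), THF, 0 °C → rt; then I2, −78 °C
Reagents that add atoms: iodine, [I][I]
Why: Hydroxyl-directed trans-hydroalumination of a propargylic alcohol followed by iodinolysis: the aluminium hydride bound to O15 delivers hydrogen to C14 and aluminium to C13, and iodine replaces aluminium with retention, so the alkene should have iodine cis to C15 (2Z) as the lactone closure requires.

Step 24
Reactants: 35 Z-13-iodoalkene; 36 carbon monoxide
Product: 37 3-{2-[(1R,2S,4aS,8aS)-5,5-bis(TBSOCH2)-2-(hydroxymethyl)-8a-methyldecahydronaphthalen-1-yl]ethyl}furan-2(5H)-one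
Conditions: PdCl2(PPh3)2 (5 mol%), K2CO3, CO (1 atm), THF, 50 °C
Reagents that add atoms: carbon monoxide (36), [C-]#[O+]
Why: Palladium-catalysed carbonylative lactonisation: zerovalent palladium formed in the flask inserts into the C13–I bond, CO insertion brings in C16 and the cis O15–H captures the acylpalladium to close the five-membered butenolide ring, whereas O17–H could only form an eight-membered ring.

Step 25
Reactants: 37 bis-silylated butenolide
Product: 38 3-{2-[(1R,2S,4aS,8aS)-2,5,5-tris(hydroxymethyl)-8a-methyldecahydronaphthalen-1-yl]ethyl}furan-2(5H)-one (target)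
Conditions: HF·pyridine, THF, 0 °C → rt
Reagents that add atoms: none
Why: Fluoride-driven cleavage of both silyl ethers under slightly acidic conditions, chosen because the butenolide is sensitive to base; no stereocentre is involved and the product is the target.

Compound list
1 | 1-iodo-3,5-dimethoxybenzene | COc1cc(I)cc(OC)c1 | starting material
2 | allyl alcohol | C=CCO | starting material
3 | 3-(3,5-dimethoxyphenyl)propanal | O=CCCc1cc(OC)cc(OC)c1 | intermediate
4 | vinylmagnesium bromide | C=C[Mg]Br | starting material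
5 | rac-5-(3,5-dimethoxyphenyl)pent-1-en-3-ol | C=CC(O)CCc1cc(OC)cc(OC)c1 | intermediate
6 | triethyl orthoacetate | CC(OCC)(OCC)OCC | starting material
7 | ketene acetal of 5: 1-{3-[(1-ethoxyethenyl)oxy]pent-4-en-1-yl}-3,5-dimethoxybenzene | C=C(OCC)OC(C=C)CCc1cc(OC)cc(OC)c1 | intermediate
8 | ethyl (4E)-7-(3,5-dimethoxyphenyl)hept-4-enoate | CCOC(=O)CC/C=C/CCc1cc(OC)cc(OC)c1 | intermediate
9 | (4E)-7-(3,5-dimethoxyphenyl)hept-4-enal | O=CCC/C=C/CCc1cc(OC)cc(OC)c1 | intermediate
10 | isopropenylmagnesium bromide | C=C(C)[Mg]Br | starting material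
11 | rac-(6E)-9-(3,5-dimethoxyphenyl)-2-methylnona-1,6-dien-3-ol | C=C(C)C(O)CC/C=C/CCc1cc(OC)cc(OC)c1 | intermediate
12 | ketene acetal of 11: 1-{(3E)-7-[(1-ethoxyethenyl)oxy]-8-methylnona-3,8-dien-1-yl}-3,5-dimethoxybenzene | C=C(OCC)OC(C(C)=C)CC/C=C/CCc1cc(OC)cc(OC)c1 | intermediate
13 | ethyl (4E,8E)-11-(3,5-dimethoxyphenyl)-4-methylundeca-4,8-dienoate | CCOC(=O)CC/C(C)=C/CC/C=C/CCc1cc(OC)cc(OC)c1 | intermediate
14 | (4E,8E)-11-(3,5-dimethoxyphenyl)-4-methylundeca-4,8-dienal | O=CCC/C(C)=C/CC/C=C/CCc1cc(OC)cc(OC)c1 | intermediate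
15 | ethyl (triphenylphosphoranylidene)acetate | CCOC(=O)C=P(c1ccccc1)(c1ccccc1)c1ccccc1 | starting material
16 | iodo ylide: ethyl iodo(triphenylphosphoranylidene)acetate | CCOC(=O)C(I)=P(c1ccccc1)(c1ccccc1)c1ccccc1 | intermediate
17 | ethyl (2Z,6E,10E)-13-(3,5-dimethoxyphenyl)-2-iodo-6-methyltrideca-2,6,10-trienoate | CCOC(=O)/C(I)=C/CC/C(C)=C/CC/C=C/CCc1cc(OC)cc(OC)c1 | intermediate
18 | (tributylstannyl)methanol | CCCC[Sn](CCCC)(CCCC)CO | starting material
19 | ethyl (2E,6E,10E)-13-(3,5-dimethoxyphenyl)-2-(hydroxymethyl)-6-methyltrideca-2,6,10-trienoate | CCOC(=O)/C(CO)=C/CC/C(C)=C/CC/C=C/CCc1cc(OC)cc(OC)c1 | intermediate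
20 | ethyl (2E,6E,10E)-2-(TBSOCH2)-13-(3,5-dimethoxyphenyl)-6-methyltrideca-2,6,10-trienoate | CCOC(=O)/C(CO[Si](C)(C)C(C)(C)C)=C/CC/C(C)=C/CC/C=C/CCc1cc(OC)cc(OC)c1 | intermediate
21 | (2Z,6E,10E)-2-(TBSOCH2)-13-(3,5-dimethoxyphenyl)-6-methyltrideca-2,6,10-trien-1-ol | OC/C(CO[Si](C)(C)C(C)(C)C)=C/CC/C(C)=C/CC/C=C/CCc1cc(OC)cc(OC)c1 | intermediate
22 | [(2S,3R)-2-(TBSOCH2)-3-[(3E,7E)-10-(3,5-dimethoxyphenyl)-3-methyldeca-3,7-dien-1-yl]oxiran-2-yl]methanol | OC[C@@]1(CO[Si](C)(C)C(C)(C)C)O[C@@H]1CC/C(C)=C/CC/C=C/CCc1cc(OC)cc(OC)c1 | intermediate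
23 | (3R)-2,2-bis(TBSOCH2)-3-[(3E,7E)-10-(3,5-dimethoxyphenyl)-3-methyldeca-3,7-dien-1-yl]oxirane (key-step precursor) | CC(C)(C)[Si](C)(C)OCC1(CO[Si](C)(C)C(C)(C)C)O[C@@H]1CC/C(C)=C/CC/C=C/CCc1cc(OC)cc(OC)c1 | intermediate
24 | (4bS,6aS,8R,10aS,10bR)-7,7-bis(TBSOCH2)-2,4-dimethoxy-10a-methyl-4b,5,6,6a,7,8,9,10,10a,10b,11,12-dodecahydrochrysen-8-ol (key-step product) | C[C@@]12CC[C@@H](O)C(CO[Si](C)(C)C(C)(C)C)(CO[Si](C)(C)C(C)(C)C)[C@H]1CC[C@H]3[C@H]2CCc4cc(OC)cc(OC)c34 | intermediate
25 | O-(C3) 1H-imidazole-1-carbothioate of 24 | C[C@@]12CC[C@@H](OC(=S)n5ccnc5)C(CO[Si](C)(C)C(C)(C)C)(CO[Si](C)(C)C(C)(C)C)[C@H]1CC[C@H]3[C@H]2CCc4cc(OC)cc(OC)c34 | intermediate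
26 | (4bS,6aS,10aS,10bR)-7,7-bis(TBSOCH2)-2,4-dimethoxy-10a-methyl-4b,5,6,6a,7,8,9,10,10a,10b,11,12-dodecahydrochrysene | C[C@@]12CCCC(CO[Si](C)(C)C(C)(C)C)(CO[Si](C)(C)C(C)(C)C)[C@H]1CC[C@H]3[C@H]2CCc4cc(OC)cc(OC)c34 | intermediate
27 | (1R,2S,4aS,8aS)-1-(2-carboxyethyl)-5,5-bis(TBSOCH2)-8a-methyldecahydronaphthalene-2-carboxylic acid | C[C@@]12CCCC(CO[Si](C)(C)C(C)(C)C)(CO[Si](C)(C)C(C)(C)C)[C@H]1CC[C@H](C(=O)O)[C@H]2CCC(=O)O | intermediate
28 | methyl (1R,2S,4aS,8aS)-5,5-bis(TBSOCH2)-1-(3-methoxy-3-oxopropyl)-8a-methyldecahydronaphthalene-2-carboxylate | C[C@@]12CCCC(CO[Si](C)(C)C(C)(C)C)(CO[Si](C)(C)C(C)(C)C)[C@H]1CC[C@H](C(=O)OC)[C@H]2CCC(=O)OC | intermediate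
29 | methyl (1R,2S,4aS,8aS)-5,5-bis(TBSOCH2)-1-{3-[methoxy(methyl)amino]-3-oxopropyl}-8a-methyldecahydronaphthalene-2-carboxylate | C[C@@]12CCCC(CO[Si](C)(C)C(C)(C)C)(CO[Si](C)(C)C(C)(C)C)[C@H]1CC[C@H](C(=O)OC)[C@H]2CCC(=O)N(C)OC | intermediate
30 | 3-[(1R,2S,4aS,8aS)-5,5-bis(TBSOCH2)-2-(hydroxymethyl)-8a-methyldecahydronaphthalen-1-yl]propanal | C[C@@]12CCCC(CO[Si](C)(C)C(C)(C)C)(CO[Si](C)(C)C(C)(C)C)[C@H]1CC[C@H](CO)[C@H]2CCC=O | intermediate
31 | dimethyl (1-diazo-2-oxopropyl)phosphonate | COP(=O)(OC)C(=[N+]=[N-])C(C)=O | starting material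
32 | [(1R,2S,4aS,8aS)-1-(but-3-yn-1-yl)-5,5-bis(TBSOCH2)-8a-methyldecahydronaphthalen-2-yl]methanol | C[C@@]12CCCC(CO[Si](C)(C)C(C)(C)C)(CO[Si](C)(C)C(C)(C)C)[C@H]1CC[C@H](CO)[C@H]2CCC#C | intermediate
33 | paraformaldehyde (written as formaldehyde) | C=O | starting material
34 | 5-[(1R,2S,4aS,8aS)-5,5-bis(TBSOCH2)-2-(hydroxymethyl)-8a-methyldecahydronaphthalen-1-yl]pent-2-yn-1-ol | C[C@@]12CCCC(CO[Si](C)(C)C(C)(C)C)(CO[Si](C)(C)C(C)(C)C)[C@H]1CC[C@H](CO)[C@H]2CCC#CCO | intermediate
35 | (2Z)-5-[(1R,2S,4aS,8aS)-5,5-bis(TBSOCH2)-2-(hydroxymethyl)-8a-methyldecahydronaphthalen-1-yl]-3-iodopent-2-en-1-ol | C[C@@]12CCCC(CO[Si](C)(C)C(C)(C)C)(CO[Si](C)(C)C(C)(C)C)[C@H]1CC[C@H](CO)[C@H]2CC/C(I)=C/CO | intermediate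
36 | carbon monoxide | [C-]#[O+] | starting material
37 | 3-{2-[(1R,2S,4aS,8aS)-5,5-bis(TBSOCH2)-2-(hydroxymethyl)-8a-methyldecahydronaphthalen-1-yl]ethyl}furan-2(5H)-one | C[C@@]12CCCC(CO[Si](C)(C)C(C)(C)C)(CO[Si](C)(C)C(C)(C)C)[C@H]1CC[C@H](CO)[C@H]2CCC1=CCOC1=O | intermediate
38 | 3-{2-[(1R,2S,4aS,8aS)-2,5,5-tris(hydroxymethyl)-8a-methyldecahydronaphthalen-1-yl]ethyl}furan-2(5H)-one | C[C@@]12CCCC(CO)(CO)[C@H]1CC[C@H](CO)[C@H]2CCC1=CCOC1=O | target

Total step count: 25. Longest linear sequence: 25 steps (1 to 38); every other partner is purchased.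

Steps most likely to fail

Step 14 (cyclisation). The two β-silyloxy groups slow ionisation at C4, and the internal alkene is only disubstituted. Hydride migration within the opened oxirane, or proton loss from C10 after the first ring closure, may therefore overtake closure of rings B and C. The fallback sets out from 23 and comes back at 24. It splits the cascade into two cationic events with different initiators:
- Compound 23 is treated with MeAlCl2 as before, and the product of ring A closure alone, the monocyclic alcohol F1, is accepted and isolated.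
- Its C1=C10 alkene is then protonated with a Lewis acid-assisted Brønsted acid (SnCl4 with 2-methoxyphenol, toluene, −78 °C). In this medium proton loss is reversible.
- The regenerated C10 cation can therefore be funnelled through E-C8=C9 and the arene to 24. The chair control is the same, because C5 already carries its chain equatorially.
- Any silyl ether lost on the way is put back with TBSCl.

Step 17 (arene degradation). During the long exposure to acidic periodate that is needed to burn the ring down, the silyl ethers may be hydrolysed, or the C–H bonds next to their oxygen atoms may be oxidised. The fallback sets out from 26 and comes back at 28. It changes the protecting-group plan around the oxidation: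
- Bu4NF removes both silyl groups to give the diol F2.
- Ac2O in pyridine gives the diacetate F3, whose ester groups are inert to RuO4 and to acid.
- Oxidation as in step 17 gives the diacid diacetate F4, and MeI with K2CO3 gives the dimethyl ester diacetate F5.
- K2CO3 in MeOH removes only the acetates, because exchange at the methyl esters is degenerate, and gives the diester diol F6.
- TBSCl with imidazole returns 28.

Step 19 (telling C13 from C17). The magnesium amide may not discriminate enough between the two esters, which would lead to double amidation or to a mixture. The fallback sets out from 28 and comes back at 32. It rests on differences of functional group instead: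
- One equivalent of LiOH in aqueous THF hydrolyses the chain ester first, to the mono acid F7. Over-hydrolysed material can be re-esterified to 28.
- BH3·THF reduces the free acid but not the ester, to the hydroxy ester F8.
- Dess–Martin periodinane gives the aldehyde ester F9.
- Reagent 31 with K2CO3 in MeOH gives the alkyne ester F10.
- LiAlH4 reduces the C17 ester to give 32.

Further compounds
F1 | step 14 | (1R,3S)-2,2-bis(TBSOCH2)-3-[(3E)-6-(3,5-dimethoxyphenyl)hex-3-en-1-yl]-4-methylcyclohex-4-en-1-ol | CC1=CC[C@@H](O)C(CO[Si](C)(C)C(C)(C)C)(CO[Si](C)(C)C(C)(C)C)[C@H]1CC/C=C/CCc1cc(OC)cc(OC)c1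
F2 | step 17 | [(4bS,6aS,10aS,10bR)-2,4-dimethoxy-10a-methyl-4b,5,6,6a,8,9,10,10a,10b,11,12-undecahydrochrysene-7,7-diyl]dimethanol | C[C@@]12CCCC(CO)(CO)[C@H]1CC[C@H]3[C@H]2CCc4cc(OC)cc(OC)c34
F3 | step 17 | diacetate of F2 | C[C@@]12CCCC(COC(C)=O)(COC(C)=O)[C@H]1CC[C@H]3[C@H]2CCc4cc(OC)cc(OC)c34
F4 | step 17 | (1R,2S,4aS,8aS)-5,5-bis(acetoxymethyl)-1-(2-carboxyethyl)-8a-methyldecahydronaphthalene-2-carboxylic acid | C[C@@]12CCCC(COC(C)=O)(COC(C)=O)[C@H]1CC[C@H](C(=O)O)[C@H]2CCC(=O)O
F5 | step 17 | methyl (1R,2S,4aS,8aS)-5,5-bis(acetoxymethyl)-1-(3-methoxy-3-oxopropyl)-8a-methyldecahydronaphthalene-2-carboxylate | C[C@@]12CCCC(COC(C)=O)(COC(C)=O)[C@H]1CC[C@H](C(=O)OC)[C@H]2CCC(=O)OC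
F6 | step 17 | methyl (1R,2S,4aS,8aS)-5,5-bis(hydroxymethyl)-1-(3-methoxy-3-oxopropyl)-8a-methyldecahydronaphthalene-2-carboxylate | C[C@@]12CCCC(CO)(CO)[C@H]1CC[C@H](C(=O)OC)[C@H]2CCC(=O)OC
F7 | step 19 | 3-[(1R,2S,4aS,8aS)-5,5-bis(TBSOCH2)-2-(methoxycarbonyl)-8a-methyldecahydronaphthalen-1-yl]propanoic acid | C[C@@]12CCCC(CO[Si](C)(C)C(C)(C)C)(CO[Si](C)(C)C(C)(C)C)[C@H]1CC[C@H](C(=O)OC)[C@H]2CCC(=O)O
F8 | step 19 | methyl (1R,2S,4aS,8aS)-5,5-bis(TBSOCH2)-1-(3-hydroxypropyl)-8a-methyldecahydronaphthalene-2-carboxylate | C[C@@]12CCCC(CO[Si](C)(C)C(C)(C)C)(CO[Si](C)(C)C(C)(C)C)[C@H]1CC[C@H](C(=O)OC)[C@H]2CCCO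
F9 | step 19 | methyl (1R,2S,4aS,8aS)-5,5-bis(TBSOCH2)-8a-methyl-1-(3-oxopropyl)decahydronaphthalene-2-carboxylate | C[C@@]12CCCC(CO[Si](C)(C)C(C)(C)C)(CO[Si](C)(C)C(C)(C)C)[C@H]1CC[C@H](C(=O)OC)[C@H]2CCC=O
F10 | step 19 | methyl (1R,2S,4aS,8aS)-1-(but-3-yn-1-yl)-5,5-bis(TBSOCH2)-8a-methyldecahydronaphthalene-2-carboxylate | C[C@@]12CCCC(CO[Si](C)(C)C(C)(C)C)(CO[Si](C)(C)C(C)(C)C)[C@H]1CC[C@H](C(=O)OC)[C@H]2CCC#C
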